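**Plan**
1. Cuts: O1–C2 and C2–C3 of flavone unit 1 (oxidative chalcone closure, Claisen–Schmidt). Then O1''–C2'', C3''–C4'' and C4''–C4a'' of the apigenin unit (ynone closure, acetylide addition, ortho-formylation). Last, C8''–C8a'' and C6''–C7'' of its ring A (benzannulation).
2. Enabling feature: ring A of the apigenin unit is a benzene with oxygen on C5'', C7'' and C8a'' and the dimethoxyphenyl ring on C8''. C8''–C7'' maps onto a polarised Ar–C≡C–OSi unit and C8a''–C4a''–C5''–C6'' onto the four ring carbons of 3-ethoxycyclobutenone, so the hindered 3'–8'' biaryl bond enters as an aryl–alkyne bond.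
3. Forward order: central ring (5-iodovanillin) → aryl siloxyalkyne → ring A of unit 2 → ring C of unit 2 → chalcone → ring C of unit 1 → one global deprotection.
4. The three ring A oxygens emerge distinct: free OH (future O1''), silyl ether at C7'', ethyl ether at C5''. The ethyl ether stays to the last step and so excludes 8-aryl/6-aryl (Wessely–Moser) scrambling.
5. Stereochemistry: the target has no stereocentre. The sp3 centres that appear on the way are racemic and are erased, and the E-alkene of the chalcone is consumed.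

Key step: step 6

Assumption: the 3'–8'' biaryl axis is treated as configurationally labile, since the target structure carries no stereodescriptor. Locants: unprimed = chromone of unit 1, primed = central dimethoxyphenyl ring, double-primed = chromone of the apigenin unit (unit 2), triple-primed = its 4-hydroxyphenyl ring.

**Step 1**
Reactants: 1 5-iodovanillin (4-hydroxy-3-iodo-5-methoxybenzaldehyde)
Product: 2 3-iodo-4,5-dimethoxybenzaldehyde
Conditions: MeI, K2CO3, DMF, rt
Reagents that add atoms: iodomethane, CI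
Why: Williamson O-methylation of the acidic phenol under carbonate conditions, which touch neither the aldehyde nor the aryl iodide.

**Step 2**
Reactants: 2 3-iodo-4,5-dimethoxybenzaldehyde
Product: 3 2-(3-iodo-4,5-dimethoxyphenyl)-1,3-dioxolane
Conditions: HOCH2CH2OH, p-TsOH·H2O (cat.), PhMe, reflux, Dean–Stark
Reagents that add atoms: ethylene glycol, OCCO
Why: Acid-catalysed acetalisation with azeotropic water removal masks the aldehyde against the organolithium steps, and a cyclic acetal is chosen because it tolerates silica gel, hot toluene and brief contact with a silyl triflate better than an acyclic one.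

**Step 3**
Reactants: 3 2-(3-iodo-4,5-dimethoxyphenyl)-1,3-dioxolane
Product: 4 {[5-(1,3-dioxolan-2-yl)-2,3-dimethoxyphenyl]ethynyl}trimethylsilane
Conditions: Me3SiC≡CH, PdCl2(PPh3)2 (cat.), CuI (cat.), Et3N, THF, rt → 40 °C
Reagents that add atoms: ethynyltrimethylsilane, C#C[Si](C)(C)C
Why: Sonogashira coupling of an aryl iodide, which proceeds under mild basic conditions that leave the acetal intact despite the ortho-methoxy group.

**Step 4**
Reactants: 4 {[5-(1,3-dioxolan-2-yl)-2,3-dimethoxyphenyl]ethynyl}trimethylsilane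
Product: 5 2-(3-ethynyl-4,5-dimethoxyphenyl)-1,3-dioxolane
Conditions: K2CO3 (cat.), MeOH, rt
Reagents that add atoms: none
Why: Base-catalysed methanolysis of the C(sp)–Si bond (protodesilylation) is standard for alkynylsilanes and is harmless to acetal and ethers.

**Step 5**
Reactants: 5 2-(3-ethynyl-4,5-dimethoxyphenyl)-1,3-dioxolane
Product: 8 {[5-(1,3-dioxolan-2-yl)-2,3-dimethoxyphenyl]ethynyloxy}triisopropylsilane, via lithium acetylide 6 (not isolated), via lithium ynolate 7 (not isolated)
Conditions: n-BuLi (1.0 equiv), THF, −78 °C; LiOOt-Bu (from t-BuOOH and LiN(SiMe3)2), −78 → 0 °C; TIPSOTf (1.05 equiv), −78 → 0 °C; Et3N-deactivated silica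
Reagents that add atoms: tert-butyl hydroperoxide, CC(C)(C)OO; triisopropylsilyl trifluoromethanesulfonate, CC(C)[Si](C(C)C)(C(C)C)OS(=O)(=O)C(F)(F)F
Why: Electrophilic oxygen transfer from lithium tert-butyl peroxide to a lithium arylacetylide gives the ynolate, the bulky silyl triflate traps it on oxygen (known siloxyalkyne synthesis from terminal aryl alkynes), and the lithium tert-butoxide formed alongside buffers the acetal against any excess triflate.

**Step 6**
Reactants: 8 {[5-(1,3-dioxolan-2-yl)-2,3-dimethoxyphenyl]ethynyloxy}triisopropylsilane; 9 3-ethoxycyclobut-2-en-1-one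
Product: 14 2-[5-(1,3-dioxolan-2-yl)-2,3-dimethoxyphenyl]-5-ethoxy-3-(triisopropylsilyloxy)phenol, via vinylketene 10 (not isolated), via vinylcyclobutenone 11 (not isolated), via dienylketene 12 (not isolated), via cyclohexadienone 13 (not isolated)
Conditions: 9 (1.1 equiv, added over 4 h), PhMe, 110 °C, then 135 °C (sealed vessel), Ar
Reagents that add atoms: none
Why: Danheiser benzannulation: thermal 4π electrocyclic opening of 9 gives vinylketene 10, whose carbonyl carbon is attacked by the nucleophilic, aryl-bearing alkyne carbon of 8 in a regiospecific [2+2] cycloaddition that forms C8a''–C8'' and C6''–C7'' (11). Reversible 4π opening of 11 gives dienylketene 12, and ring A of unit 2 closes by a thermal disrotatory 6π electrocyclisation joining C8a'' to C4a'' (13), after which enolisation delivers phenol 14; in sum the alkyne is inserted into the C1–C2 bond of the cyclobutenone. The closest known reaction type is this same benzannulation as run with 3-alkylcyclobutenones and alkyl-substituted triisopropylsiloxyalkynes, which gives resorcinol monosilyl ethers. No stereocentre has to be controlled, because the one sp3 centre of 11 is racemic and vanishes on ring opening. The selectivity needed is regiochemical (free OH next to the aryl group, silyl ether on its other side, ethyl ether para to it) and is secured by the oxygen-donor polarisation of the siloxyalkyne, which leaves the aryl-bearing carbon as the only nucleophilic terminus for the ketene carbonyl. Slow addition of 9 keeps 10 dilute and should hold back its dimerisation and its capture by the product phenol.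

**Step 7**
Reactants: 14 2-[5-(1,3-dioxolan-2-yl)-2,3-dimethoxyphenyl]-5-ethoxy-3-(triisopropylsilyloxy)phenol
Product: 15 3-[5-(1,3-dioxolan-2-yl)-2,3-dimethoxyphenyl]-6-ethoxy-2-hydroxy-4-(triisopropylsilyloxy)benzaldehyde
Conditions: MgCl2, Et3N, (CH2O)n, MeCN, reflux; sat. aq. NH4Cl work-up
Reagents that add atoms: paraformaldehyde (as formaldehyde), C=O
Why: Casnati–Skattebøl ortho-formylation, in which the magnesium phenoxide delivers formaldehyde only to an ortho carbon; C8'' is blocked, so C4a'' alone reacts and the electronically competitive C6'' is left untouched.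

**Step 8**
Reactants: 16 4-(benzyloxy)benzaldehyde
Product: 17 1-(benzyloxy)-4-ethynylbenzene
Conditions: dimethyl (1-diazo-2-oxopropyl)phosphonate, K2CO3, MeOH, rt
Reagents that add atoms: dimethyl (1-diazo-2-oxopropyl)phosphonate, CC(=O)C(=[N+]=[N-])P(=O)(OC)OC
Why: Ohira–Bestmann variant of the Seyferth–Gilbert homologation converts an aryl aldehyde into the terminal alkyne in one mild step that leaves the benzyl ether alone.

**Step 9**
Reactants: 15 3-[5-(1,3-dioxolan-2-yl)-2,3-dimethoxyphenyl]-6-ethoxy-2-hydroxy-4-(triisopropylsilyloxy)benzaldehyde; 17 1-(benzyloxy)-4-ethynylbenzene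
Product: 19 (±)-6-{3-[4-(benzyloxy)phenyl]-1-hydroxyprop-2-yn-1-yl}-2-[5-(1,3-dioxolan-2-yl)-2,3-dimethoxyphenyl]-5-ethoxy-3-(triisopropylsilyloxy)phenol, via lithium arylacetylide 18 (not isolated)
Conditions: 17 (2.5 equiv), n-BuLi (2.4 equiv), THF, −78 °C; then 15, −78 → 0 °C; aq. NH4Cl
Reagents that add atoms: none
Why: 1,2-Addition of a lithium acetylide to an unprotected salicylaldehyde, in which the first equivalent deprotonates the phenol and the second adds to the lithium-chelated aldehyde; the new carbinol centre is formed racemic without control because step 10 erases it.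

**Step 10**
Reactants: 19 (±)-propargylic alcohol of step 9
Product: 20 3-[4-(benzyloxy)phenyl]-1-{3-[5-(1,3-dioxolan-2-yl)-2,3-dimethoxyphenyl]-6-ethoxy-2-hydroxy-4-(triisopropylsilyloxy)phenyl}prop-2-yn-1-one
Conditions: MnO2 (activated, excess), CH2Cl2, rt
Reagents that add atoms: none
Why: MnO2 oxidation is selective for the doubly activated (benzylic and propargylic) alcohol, and the meta-oxygenated phenol cannot be oxidised to a quinone.

**Step 11**
Reactants: 20 ortho-hydroxyaryl ynone of step 10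
Product: 21 2-[4-(benzyloxy)phenyl]-8-[5-(1,3-dioxolan-2-yl)-2,3-dimethoxyphenyl]-5-ethoxy-7-(triisopropylsilyloxy)-4H-chromen-4-one
Conditions: DMAP (20 mol %), DMF, rt
Reagents that add atoms: none
Why: DMAP-catalysed 6-endo-dig oxa-Michael cyclisation of an ortho-alkynoylphenol, in which reversible addition of the nucleophilic catalyst to the ynone β-carbon directs O1'' to C2'' (flavone) and not to the α-carbon (aurone); only the C8a'' oxygen is free to close.

**Step 12**
Reactants: 21 flavone acetal of step 11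
Product: 22 3-{2-[4-(benzyloxy)phenyl]-5-ethoxy-4-oxo-7-(triisopropylsilyloxy)-4H-chromen-8-yl}-4,5-dimethoxybenzaldehyde
Conditions: 1 M aq. HCl, THF, rt
Reagents that add atoms: water, O
Why: Acid hydrolysis of the electron-rich aryl dioxolane is fast under conditions to which aryl silyl, benzyl and alkyl ethers and the chromone are stable.

**Step 13**
Reactants: 23 2,4,6-trihydroxyacetophenone
Product: 24 1-[2,4-bis(benzyloxy)-6-hydroxyphenyl]ethan-1-one
Conditions: BnBr (2.1 equiv), K2CO3, DMF, rt → 50 °C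
Reagents that add atoms: benzyl bromide, BrCc1ccccc1
Why: Selective Williamson benzylation in which one ortho hydroxyl stays free because its hydrogen bond to the acetyl carbonyl lowers its nucleophilicity.

**Step 14**
Reactants: 22 flavone aldehyde of step 12; 24 1-[2,4-bis(benzyloxy)-6-hydroxyphenyl]ethan-1-one
Product: 26 2-[4-(benzyloxy)phenyl]-8-{5-[(E)-3-(2,4-bis(benzyloxy)-6-hydroxyphenyl)-3-oxoprop-1-en-1-yl]-2,3-dimethoxyphenyl}-5-ethoxy-7-hydroxy-4H-chromen-4-one, via potassium phenoxide aldehyde 25 (not isolated)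
Conditions: KOH (excess), EtOH/THF, rt; then aq. HCl to pH 4–5
Reagents that add atoms: none
Why: Claisen–Schmidt condensation of the non-enolisable aldehyde with the methyl ketone enolate gives the E-enone under thermodynamic control, while hydroxide first cleaves the silyl ether of the acidic C7'' phenol to phenoxide 25, whose charge shields the chromone of unit 2 from hydroxide.

**Step 15**
Reactants: 26 chalcone of step 14
Product: 27 8-{5-[5,7-bis(benzyloxy)-4-oxo-4H-chromen-2-yl]-2,3-dimethoxyphenyl}-2-[4-(benzyloxy)phenyl]-5-ethoxy-7-hydroxy-4H-chromen-4-one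
Conditions: I2 (10 mol %), DMSO, 120 °C
Reagents that add atoms: none
Why: Iodine-catalysed oxidative cyclisation of a 2'-hydroxychalcone in DMSO (6-endo oxa-Michael closure of O1–C2, then dehydrogenation with DMSO as terminal oxidant) is the standard chalcone-to-flavone conversion and tolerates benzyl ethers and free phenols.

**Step 16**
Reactants: 27 tri-O-benzyl 5''-O-ethyl biflavone of step 15
Product: 28 5'-methoxybilobetin
Conditions: BCl3 (excess), C6HMe5 (excess), CH2Cl2, −78 → 0 °C; MeOH, then aq. HCl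
Reagents that add atoms: none
Why: BCl3 with pentamethylbenzene as a non-basic benzyl cation trap cleaves aryl benzyl ethers at −78 °C, and on warming the six-membered boron chelate between the C4'' carbonyl and O5'' lets chloride remove the peri ethyl group, whereas the unchelated C4' and C5' methyl ethers should stay intact at or below 0 °C.

**Compound list**
1 | 5-iodovanillin | COc1cc(C=O)cc(I)c1O | starting material
2 | 3-iodo-4,5-dimethoxybenzaldehyde | COc1cc(C=O)cc(I)c1OC | intermediate
3 | 2-(3-iodo-4,5-dimethoxyphenyl)-1,3-dioxolane | COc1cc(C2OCCO2)cc(I)c1OC | intermediate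
4 | {[5-(1,3-dioxolan-2-yl)-2,3-dimethoxyphenyl]ethynyl}trimethylsilane | COc1cc(C2OCCO2)cc(C#C[Si](C)(C)C)c1OC | intermediate
5 | 2-(3-ethynyl-4,5-dimethoxyphenyl)-1,3-dioxolane | COc1cc(C2OCCO2)cc(C#C)c1OC | intermediate
6 | lithium acetylide of 5 (formed in the flask) | COc1cc(C2OCCO2)cc(C#[C-])c1OC.[Li+] | intermediate
7 | lithium [5-(1,3-dioxolan-2-yl)-2,3-dimethoxyphenyl]ethynolate (formed in the flask) | COc1cc(C2OCCO2)cc(C#C[O-])c1OC.[Li+] | intermediate
8 | {[5-(1,3-dioxolan-2-yl)-2,3-dimethoxyphenyl]ethynyloxy}triisopropylsilane | COc1cc(C2OCCO2)cc(C#CO[Si](C(C)C)(C(C)C)C(C)C)c1OC | intermediate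
9 | 3-ethoxycyclobut-2-en-1-one | CCOC1=CC(=O)C1 | starting material
10 | 3-ethoxybuta-1,3-dien-1-one (vinylketene, formed in the flask) | C=C(OCC)C=C=O | intermediate
11 | (±)-2-[5-(1,3-dioxolan-2-yl)-2,3-dimethoxyphenyl]-4-(1-ethoxyvinyl)-3-(triisopropylsilyloxy)cyclobut-2-en-1-one (formed in the flask) | COc1cc(C2OCCO2)cc(C2=C(O[Si](C(C)C)(C(C)C)C(C)C)C(C(=C)OCC)C2=O)c1OC | intermediate
12 | 2-aryl-5-ethoxy-3-(triisopropylsilyloxy)hexa-1,3,5-trien-1-one, ketene and ethoxyvinyl groups cis on the central alkene (dienylketene, formed in the flask) | COc1cc(C2OCCO2)cc(C(=C=O)/C(O[Si](C(C)C)(C(C)C)C(C)C)=C\C(=C)OCC)c1OC | intermediate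
13 | 2-[5-(1,3-dioxolan-2-yl)-2,3-dimethoxyphenyl]-5-ethoxy-3-(triisopropylsilyloxy)cyclohexa-2,4-dien-1-one (formed in the flask) | COc1cc(C2OCCO2)cc(C2=C(O[Si](C(C)C)(C(C)C)C(C)C)C=C(OCC)CC2=O)c1OC | intermediate
14 | 2-[5-(1,3-dioxolan-2-yl)-2,3-dimethoxyphenyl]-5-ethoxy-3-(triisopropylsilyloxy)phenol | COc1cc(C2OCCO2)cc(-c2c(O)cc(OCC)cc2O[Si](C(C)C)(C(C)C)C(C)C)c1OC | intermediate
15 | 3-[5-(1,3-dioxolan-2-yl)-2,3-dimethoxyphenyl]-6-ethoxy-2-hydroxy-4-(triisopropylsilyloxy)benzaldehyde | COc1cc(C2OCCO2)cc(-c2c(O)c(C=O)c(OCC)cc2O[Si](C(C)C)(C(C)C)C(C)C)c1OC | intermediate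
16 | 4-(benzyloxy)benzaldehyde | O=Cc1ccc(OCc2ccccc2)cc1 | starting material
17 | 1-(benzyloxy)-4-ethynylbenzene | C#Cc1ccc(OCc2ccccc2)cc1 | intermediate
18 | lithium [4-(benzyloxy)phenyl]acetylide (formed in the flask) | [Li+].[C-]#Cc1ccc(OCc2ccccc2)cc1 | intermediate
19 | (±)-6-{3-[4-(benzyloxy)phenyl]-1-hydroxyprop-2-yn-1-yl}-2-[5-(1,3-dioxolan-2-yl)-2,3-dimethoxyphenyl]-5-ethoxy-3-(triisopropylsilyloxy)phenol | COc1cc(C2OCCO2)cc(-c2c(O)c(C(O)C#Cc3ccc(OCc4ccccc4)cc3)c(OCC)cc2O[Si](C(C)C)(C(C)C)C(C)C)c1OC | intermediate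
20 | 3-[4-(benzyloxy)phenyl]-1-{3-[5-(1,3-dioxolan-2-yl)-2,3-dimethoxyphenyl]-6-ethoxy-2-hydroxy-4-(triisopropylsilyloxy)phenyl}prop-2-yn-1-one | COc1cc(C2OCCO2)cc(-c2c(O)c(C(=O)C#Cc3ccc(OCc4ccccc4)cc3)c(OCC)cc2O[Si](C(C)C)(C(C)C)C(C)C)c1OC | intermediate
21 | 2-[4-(benzyloxy)phenyl]-8-[5-(1,3-dioxolan-2-yl)-2,3-dimethoxyphenyl]-5-ethoxy-7-(triisopropylsilyloxy)-4H-chromen-4-one | COc1cc(C2OCCO2)cc(-c2c(O[Si](C(C)C)(C(C)C)C(C)C)cc(OCC)c3c(=O)cc(-c4ccc(OCc5ccccc5)cc4)oc23)c1OC | intermediate
22 | 3-{2-[4-(benzyloxy)phenyl]-5-ethoxy-4-oxo-7-(triisopropylsilyloxy)-4H-chromen-8-yl}-4,5-dimethoxybenzaldehyde | COc1cc(C=O)cc(-c2c(O[Si](C(C)C)(C(C)C)C(C)C)cc(OCC)c3c(=O)cc(-c4ccc(OCc5ccccc5)cc4)oc23)c1OC | intermediate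
23 | 2,4,6-trihydroxyacetophenone | CC(=O)c1c(O)cc(O)cc1O | starting material
24 | 1-[2,4-bis(benzyloxy)-6-hydroxyphenyl]ethan-1-one | CC(=O)c1c(O)cc(OCc2ccccc2)cc1OCc1ccccc1 | intermediate
25 | potassium 2-[4-(benzyloxy)phenyl]-5-ethoxy-8-(5-formyl-2,3-dimethoxyphenyl)-4-oxo-4H-chromen-7-olate (formed in the flask) | COc1cc(C=O)cc(-c2c([O-])cc(OCC)c3c(=O)cc(-c4ccc(OCc5ccccc5)cc4)oc23)c1OC.[K+] | intermediate
26 | 2-[4-(benzyloxy)phenyl]-8-{5-[(E)-3-(2,4-bis(benzyloxy)-6-hydroxyphenyl)-3-oxoprop-1-en-1-yl]-2,3-dimethoxyphenyl}-5-ethoxy-7-hydroxy-4H-chromen-4-one | COc1cc(/C=C/C(=O)c2c(O)cc(OCc3ccccc3)cc2OCc2ccccc2)cc(-c2c(O)cc(OCC)c3c(=O)cc(-c4ccc(OCc5ccccc5)cc4)oc23)c1OC | intermediate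
27 | 8-{5-[5,7-bis(benzyloxy)-4-oxo-4H-chromen-2-yl]-2,3-dimethoxyphenyl}-2-[4-(benzyloxy)phenyl]-5-ethoxy-7-hydroxy-4H-chromen-4-one | COc1cc(-c2cc(=O)c3c(OCc4ccccc4)cc(OCc4ccccc4)cc3o2)cc(-c2c(O)cc(OCC)c3c(=O)cc(-c4ccc(OCc5ccccc5)cc4)oc23)c1OC | intermediate
28 | 5'-methoxybilobetin | COc1cc(-c2cc(=O)c3c(O)cc(O)cc3o2)cc(-c2c(O)cc(O)c3c(=O)cc(-c4ccc(O)cc4)oc23)c1OC | target

**Step count**
Total: 16 steps. Longest linear sequence: 14 steps from 5-iodovanillin (steps 1–7, 9–12, 14–16). Steps 8 and 13 are one-step side branches.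

**Steps most likely to fail**

Step 6 (benzannulation).
- What may go wrong: The vinylogous-ester cyclobutenone may open too slowly at temperatures at which the siloxyalkyne still resists a 1,3-silyl shift to a silylketene. The vinylketene may dimerise or acylate the product phenol. The ortho-methoxyaryl group may slow the [2+2] step.
- Fallback: It sets out from 3 and comes back at 14. The biaryl bond is made by cross-coupling and the oxygens are told apart by desymmetrisation.
 - Miyaura borylation of 3 (B2pin2, PdCl2(dppf), KOAc, dioxane, 90 °C) should give 2-[5-(1,3-dioxolan-2-yl)-2,3-dimethoxyphenyl]-4,4,5,5-tetramethyl-1,3,2-dioxaborolane F1.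
 - Separately, phloroglucinol is mono-etherified (EtOH, HCl) to 5-ethoxybenzene-1,3-diol F2. This is iodinated between its two hydroxyls (I2, NaHCO3, THF/H2O, 0 °C) to 5-ethoxy-2-iodobenzene-1,3-diol F3.
 - Suzuki–Miyaura coupling of F1 with F3 (Pd(OAc)2, SPhos, K3PO4, dioxane/H2O, 90 °C) should give 2-[5-(1,3-dioxolan-2-yl)-2,3-dimethoxyphenyl]-5-ethoxybenzene-1,3-diol F4.
 - The two hydroxyls of F4 are equivalent, so monosilylation (TIPSCl, 1 equiv, imidazole, DMF, 0 °C) leads to 14.

Step 5 (siloxyalkyne).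
- What may go wrong: Oxygen transfer to the hindered ortho-methoxyaryl acetylide may be incomplete. Silylation may occur on carbon to give a silylketene. The silyl triflate may activate the acetal. The ynol ether may hydrolyse on silica.
- Fallback: It sets out from 3 and comes back at 7 (and so at 8). The ynolate oxygen is taken from an ester instead of a peroxide.
 - Methoxycarbonylation of 3 (Pd(OAc)2, dppp, CO 1 atm, MeOH, Et3N, DMF, 70 °C) should give methyl 5-(1,3-dioxolan-2-yl)-2,3-dimethoxybenzoate F5.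
 - Addition of LiCHBr2 (CH2Br2, lithium 2,2,6,6-tetramethylpiperidide, THF, −78 °C) and enolisation with LiN(SiMe3)2 give 2,2-dibromo-1-[5-(1,3-dioxolan-2-yl)-2,3-dimethoxyphenyl]ethan-1-one F6, held as its lithium enolate.
 - Bromine–lithium exchange with n-BuLi and warming trigger the 1,2-aryl shift of the Kowalski rearrangement to ynolate 7, which is silylated as before to 8.

Step 16 (global deprotection).
- What may go wrong: The crowded C4' methyl ether, flanked by a methoxy group and the biaryl bond, may be lost to excess BCl3 on warming. Removal of the ethyl group may be incomplete. The phloroglucinol rings may be C-benzylated.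
- Fallback: It sets out from 27 and comes back at 28. The two tasks are separated and a weak, chelation-only Lewis acid is used.
 - MgI2·OEt2 (PhMe/Et2O, 80 °C) should dealkylate only the two ethers peri to a carbonyl (5''-OEt and 5-OBn). This gives 7,4'''-di-O-benzyl-5'-methoxybilobetin F7.
 - Neutral hydrogenolysis (H2 1 atm, Pd/C, THF/MeOH) then removes the two remaining benzyl groups and leaves the methyl ethers and the chromone double bonds untouched, giving 28.

**Further compounds**
F1 | step 6 | 2-[5-(1,3-dioxolan-2-yl)-2,3-dimethoxyphenyl]-4,4,5,5-tetramethyl-1,3,2-dioxaborolane | COc1cc(C2OCCO2)cc(B2OC(C)(C)C(C)(C)O2)c1OC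
F2 | step 6 | 5-ethoxybenzene-1,3-diol | CCOc1cc(O)cc(O)c1
F3 | step 6 | 5-ethoxy-2-iodobenzene-1,3-diol | CCOc1cc(O)c(I)c(O)c1
F4 | step 6 | 2-[5-(1,3-dioxolan-2-yl)-2,3-dimethoxyphenyl]-5-ethoxybenzene-1,3-diol | COc1cc(C2OCCO2)cc(-c2c(O)cc(OCC)cc2O)c1OC
F5 | step 5 | methyl 5-(1,3-dioxolan-2-yl)-2,3-dimethoxybenzoate | COC(=O)c1cc(C2OCCO2)cc(OC)c1OC
F6 | step 5 | 2,2-dibromo-1-[5-(1,3-dioxolan-2-yl)-2,3-dimethoxyphenyl]ethan-1-one | O=C(C(Br)Br)c1cc(C2OCCO2)cc(OC)c1OC
F7 | step 16 | 7,4'''-di-O-benzyl-5'-methoxybilobetin | COc1cc(-c2cc(=O)c3c(O)cc(OCc4ccccc4)cc3o2)cc(-c2c(O)cc(O)c3c(=O)cc(-c4ccc(OCc5ccccc5)cc4)oc23)c1OC
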